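In cedar and maple the partner charge, 1.01 M, stands above the substrate charge, 0.84 M, so any leftover substrate in these two flasks is not for want of partner, and what you want to know is how fast the catalyst can hand out target.

| flask | substrate | partner | free catalyst | temperature | time |
|---|---|---|---|---|---|
| cedar | 0.84 M | 1.01 M | 21 mM | −20 °C | 40 h |
| maple | 0.84 M | 1.01 M | 21 mM | 0 °C | 40 h |

    catalyst intermediate D → free catalyst + target (k1 = 0.49 h⁻¹, Ea1 = 72.0 kJ mol⁻¹)
    partner + catalyst intermediate A → catalyst intermediate B (k2 = 39 M⁻¹ h⁻¹, Ea2 = 57.0 kJ mol⁻¹)
    2 catalyst intermediate D ⇌ resting dimer, settled at all times (K3 = 100 M⁻¹, ΔH3 = −76.0 kJ mol⁻¹)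
    catalyst intermediate C ⇌ released group + catalyst intermediate D (K4 = 2.5 M, k4 = 2.3 h⁻¹, Ea4 = 75.0 kJ mol⁻¹, ΔH4 = 14.0 kJ mol⁻¹)
    substrate + free catalyst ⇌ catalyst intermediate A (K5 = 0.47 M⁻¹, k5 = 140 M⁻¹ h⁻¹, Ea5 = 53.0 kJ mol⁻¹, ΔH5 = −33.0 kJ mol⁻¹)
    catalyst intermediate B → catalyst intermediate C (k6 = 9.0 h⁻¹, Ea6 = 70.0 kJ mol⁻¹)
    target → over-reaction product (k7 = 0.065 h⁻¹, Ea7 = 88.0 kJ mol⁻¹)
    (constants at −20 °C)

- a species is counted by the substrate in it: one resting dimer counts as two
- for a step with 2 of a species take k times the square, and two of it per event
- all constants are for −20 °C and move with temperature by the activation energies and enthalpies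

- which of these there is most of at the end, counted by the substrate in it, cedar (target / catalyst intermediate D / over-reaction product / substrate)
- which of these there is most of at the end, counted by the substrate in it, maple (target / catalyst intermediate D / over-reaction product / substrate)
- how much there is at the end of the one of these that leads, in percent of the substrate charged: cedar
- how much there is at the end of the one of these that leads, in percent of the substrate charged: maple

In cedar the half-life of catalyst intermediate D by its release step, 1.4 h, is longer than that of catalyst intermediate C, 0.30 h, or that of substrate on the binding step, 0.24 h, so I take the release as the rate-limiting step, with the catalyst waiting at intermediate D and [substrate] falling at a steady rate; integrated, that rate gives a straight line, the charge minus rate times time.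

You can then solve two extreme flasks in your head. In the first no dimer forms, the whole catalyst charge stands as intermediate D, the rate is 0.0103 M h⁻¹, and cedar keeps 51.0% of its substrate. In the second the catalyst charge is shared between intermediate D and the resting dimer, the resting state, at balance: [catalyst intermediate D] plus twice K3 times its square equals the charge, which gives 8.05 mM. The release ceiling, the release constant times the [catalyst intermediate D] this balance allows, is 0.00394 M h⁻¹, and it leaves 81.2% of the substrate in cedar.

The real cedar lies between the two, and I commit to a figure near the second, since the dimer is in the scheme and the first flask ignores it. The other catalyst forms take some intermediate D away, which raises the figure, while the substrate bound in them, at most 2.50% of the charge, lowers it. Substrate then leads cedar, with more left than used.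

At maple's temperature the release constant becomes 6.00 h⁻¹ and K3 falls to 7.11 M⁻¹, so the ceiling is 0.102 M h⁻¹. At that rate the charge would clear in 8.27 h, shorter than 40 h, and target then has a half-life of 0.499 h, so I expect over-reaction product to lead maple with close to the whole charge.

The forecast says substrate in cedar at 80% and over-reaction product in maple at 99%, on the ground that “the catalyst sits mostly as intermediate D and its dimer” in the cold flask.

The simulation gives substrate at 80.5% in cedar and over-reaction product at 99.8% in maple. The difference in temperature may be called the main reason for maple's end, since without it maple's substrate stands at 80.5% instead of 0.200%. The ceiling shows the size of that change: it rises 25.9-fold, and cedar, which has lost 19.5% of its substrate, runs close to its ceiling. Maple at its ceiling would finish the first part of its turnover, half of the charge, by 4.14 h, but its binding step reaches half of its turnover later, by 5.89 h.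

The numbers of this flask come from no measurement; the run is a simulation.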